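**Plan**
- Feature used: ring C is a masked para-dioxygenated benzene (oxygen on C3' and C6', CH2OH on C4', linker on C1'). The linker CH2 and C1' are C11 and the lactone carbon C12 of sclareolide, so ring C can be grown on a C12 alkyne.
- Cuts, in order: the C3' carbinol back to the ketone and its dimethyl ketal; the C1'–O–C2' oxirane back to the dienone; the dienone back to a 4-methoxyphenol; then C2'–C3', C1'–C6' and C5'–C6' of the arene (alkyne + alkenyl chromium carbene + one CO).
- Forward: rings A and B come intact from sclareolide (C3 hydroxylation, lactone to Weinreb amide, C8 dehydration, aldehyde, alkyne). Ring C closes in one benzannulation; dearomatisation, epoxidation, ketal hydrolysis and C3' reduction finish.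
- Stereochemistry: C5, C9, C10 from sclareolide; C3 from the enzymatic hydroxylation; C1'/C2' from a tartrate-mediated epoxidation directed by the C4' hydroxymethyl; C3' from an aluminium hydride reduction steered by that hydroxymethyl and the oxirane.
- Numbering: labdane numbers for the decalin (C11 = linker CH2, C17 = exocyclic methylene on C8), primed numbers for ring C.

Key step: step 9

Assumption: D-(−)-diisopropyl tartrate is taken, by analogy with hydroxymethyl quinone monoketals lacking the α-alkyl group, to give the (1'S,2'R) oxirane in the epoxidation; the L-ester would be used if the sense proves opposite.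

Shorthand: "drimenylmethyl" = [(1S,4aR,6S,8aR)-6-hydroxy-5,5,8a-trimethyl-2-methylidenedecahydronaphthalen-1-yl]methyl (C11H2 on C9 of the 3β-hydroxy-8(17)-ene decalin); "O-TBS drimenylmethyl" is its 3-O-tert-butyldimethylsilyl ether.

**Route**

Step 1
Reactants: 1 (+)-sclareolide
Product: 2 3β-hydroxysclareolide
Conditions: C3-selective variant of the haem enzyme P450 BM3 (E. coli lysate), NADP+ (cat.), glucose dehydrogenase, D-glucose, air, KH2PO4/K2HPO4 buffer pH 8, 25 °C
Reagents that add atoms: dioxygen, O=O
Why: Enzymatic P450 C–H hydroxylation, known for this substrate, in which the enzyme pocket presents the equatorial 3β C–H of ring A to the iron-oxo unit and oxygen is inserted with retention, so the 3S (3β) alcohol is set by the enzyme where chemical oxidants would attack C2.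

Step 2
Reactants: 2 3β-hydroxysclareolide
Product: 3 3β-(tert-butyldimethylsilyloxy)sclareolide
Conditions: TBSOTf, 2,6-lutidine, CH2Cl2, 0 °C
Reagents that add atoms: tert-butyldimethylsilyl trifluoromethanesulfonate, CC(C)(C)[Si](C)(C)OS(=O)(=O)C(F)(F)F
Why: Silylation with a silyl triflate and a hindered base should cap the neopentylic equatorial alcohol, which would otherwise be dehydrated in step 4, while the lactone is inert.

Step 3
Reactants: 3 3β-(tert-butyldimethylsilyloxy)sclareolide
Product: 4 N-methoxy-N-methylamide of 3β-(TBS-oxy)-8α-hydroxy-13,14,15,16-tetranorlabdan-12-oic acid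
Conditions: MeNH(OMe)·HCl, AlMe3, CH2Cl2, 0 °C to rt; aq. potassium sodium tartrate
Reagents that add atoms: N,O-dimethylhydroxylamine hydrochloride, CNOC.Cl
Why: Weinreb amide formation by aluminium amide aminolysis opens the γ-lactone at the acyl carbon C12 and leaves the 8α tertiary alcohol, with no stereocentre touched and the silyl ether inert to AlMe3.

Step 4
Reactants: 4 N-methoxy-N-methylamide of 3β-(TBS-oxy)-8α-hydroxy-13,14,15,16-tetranorlabdan-12-oic acid
Product: 5 N-methoxy-N-methylamide of 3β-(TBS-oxy)-13,14,15,16-tetranorlabd-8(17)-en-12-oic acid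
Conditions: SOCl2, pyridine, CH2Cl2, −78 °C
Reagents that add atoms: none
Why: Dehydration through the chlorosulfite (E2 with pyridine) should give the exocyclic C8=C17 alkene, because the equatorial 8α leaving group has no antiperiplanar ring hydrogen and only a proton of the axial methyl can be removed; minor endocyclic isomers are removed by chromatography.

Step 5
Reactants: 5 N-methoxy-N-methylamide of 3β-(TBS-oxy)-13,14,15,16-tetranorlabd-8(17)-en-12-oic acid
Product: 6 3β-(TBS-oxy)-13,14,15,16-tetranorlabd-8(17)-en-12-al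
Conditions: i-Bu2AlH, THF, −78 °C; aq. potassium sodium tartrate
Reagents that add atoms: none
Why: Weinreb amide reduction stops at the aldehyde because the N-methoxy-chelated tetrahedral aluminate survives until work-up, and the alkene and silyl ether do not react.

Step 6
Reactants: 6 3β-(TBS-oxy)-13,14,15,16-tetranorlabd-8(17)-en-12-al
Product: 7 3β-(TBS-oxy)-14,15,16-trinorlabd-8(17)-en-12-yne (C9–C11H2–C12≡CH)
Conditions: MeC(O)C(N2)P(O)(OMe)2, K2CO3, MeOH, 0 °C to rt
Reagents that add atoms: dimethyl (1-diazo-2-oxopropyl)phosphonate, CC(=O)C(=[N+]=[N-])P(=O)(OC)OC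
Why: Seyferth–Gilbert homologation in its Ohira–Bestmann form converts the aldehyde into the terminal alkyne under mild base, and since the α-carbon C11 is a methylene nothing can epimerise.

Step 7
Reactants: 8 2-bromoallyl alcohol (2-bromoprop-2-en-1-ol)
Product: 9 (2-bromoallyloxy)triisopropylsilane
Conditions: TIPSCl, imidazole, CH2Cl2, 0 °C to rt
Reagents that add atoms: chlorotriisopropylsilane, CC(C)[Si](Cl)(C(C)C)C(C)C
Why: Imidazole-promoted silylation of a primary allylic alcohol, with the vinyl bromide left untouched.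

Step 8
Reactants: 9 (2-bromoallyloxy)triisopropylsilane; 10 chromium hexacarbonyl Cr(CO)6
Product: 13 pentacarbonyl{methoxy[3-(triisopropylsilyloxy)prop-1-en-2-yl]carbene}chromium, via 2-lithioallyl silyl ether 11 (not isolated), via lithium acylchromate 12 (not isolated)
Conditions: t-BuLi (2 equiv), Et2O, −78 °C; Cr(CO)6, Et2O, −78 to 0 °C; Me3OBF4, CH2Cl2, 0 °C
Reagents that add atoms: trimethyloxonium tetrafluoroborate, C[O+](C)C.F[B-](F)(F)F
Why: Fischer carbene synthesis, in which bromine–lithium exchange gives vinyllithium 11, addition to a CO ligand gives acylchromate 12 and O-methylation gives the carbene complex; the bulky triisopropylsilyl group and the low temperature are chosen to hold back O-to-C silyl migration in 11.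

Step 9
Reactants: 7 3β-(TBS-oxy)-14,15,16-trinorlabd-8(17)-en-12-yne; 13 pentacarbonyl{methoxy[3-(triisopropylsilyloxy)prop-1-en-2-yl]carbene}chromium
Product: 15 2-(O-TBS drimenylmethyl)-4-methoxy-5-[(triisopropylsilyloxy)methyl]phenol, via tricarbonylchromium arene complex 14 (not isolated)
Conditions: THF, 50 °C, argon; then air, MeCN, rt
Reagents that add atoms: none
Why: Dötz benzannulation: 13 loses one CO on warming, alkyne 7 inserts into the Cr=C bond to give a vinylcarbene, a CO ligand inserts to give a chromium-bound dienylketene, and this closes and enolises to the phenol, first held on Cr(CO)3 as 14 and then freed by air. The closest known reaction type is exactly this benzannulation of alkenyl(methoxy)carbene complexes of zerovalent chromium with terminal alkynes. Ring C closes by 6π-electrocyclisation of the dienylketene (bond C5'–C6'), after C2'–C3' (alkyne insertion) and C1'–C6' (CO insertion) have formed. No stereocentre is created, and the decalin centres lie outside the reacting atoms. The one selectivity needed is the direction of alkyne insertion: the steric gap between the unsubstituted terminus and the carbon bearing the bulky C11H2–decalin group should put the former on the carbene carbon (C3', OMe) and the latter next to the CO-derived C6' (free OH), the pattern that the later ketal and epoxide chemistry requires. The C8=C17 alkene sits only two atoms from the alkyne, too near for the vinylcarbene to cyclopropanate it, and both silyl ethers are inert.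

Step 10
Reactants: 15 2-(O-TBS drimenylmethyl)-4-methoxy-5-[(triisopropylsilyloxy)methyl]phenol
Product: 16 2-(drimenylmethyl)-5-(hydroxymethyl)-4-methoxyphenol
Conditions: Bu4NF, THF, 60 °C, argon
Reagents that add atoms: none
Why: Fluoride desilylation should remove the primary TIPS ether at once and the hindered 3β-TBS ether on warming, at a stage where only a robust arene is present, and it frees the C4' hydroxymethyl that must direct steps 12 and 14.

Step 11
Reactants: 16 2-(drimenylmethyl)-5-(hydroxymethyl)-4-methoxyphenol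
Product: 17 2-(drimenylmethyl)-5-(hydroxymethyl)-4,4-dimethoxycyclohexa-2,5-dien-1-one
Conditions: PhI(OAc)2, MeOH, 0 °C
Reagents that add atoms: methanol, CO
Why: Hypervalent iodine oxidative dearomatisation of a 4-methoxyphenol, in which methanol traps the C3' oxocarbenium to give the quinone monoketal with C6' as the ketone; PhI(OAc)2 alone oxidises neither the alcohols nor the alkene.

Step 12
Reactants: 17 2-(drimenylmethyl)-5-(hydroxymethyl)-4,4-dimethoxycyclohexa-2,5-dien-1-one
Product: 18 (1S,6R)-1-(drimenylmethyl)-4-(hydroxymethyl)-5,5-dimethoxy-7-oxabicyclo[4.1.0]hept-3-en-2-one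
Conditions: Ph3COOH, NaN(SiMe3)2, D-(−)-diisopropyl tartrate, toluene, −60 to −40 °C
Reagents that add atoms: triphenylmethyl hydroperoxide, OOC(c1ccccc1)(c1ccccc1)c1ccccc1
Why: Tartrate-mediated nucleophilic (Weitz–Scheffer) epoxidation in which the sodium alkoxide of the C4' hydroxymethyl, the tartrate and trityl peroxide form one aggregate that delivers peroxide across the ketal to C2', the only β-carbon bearing hydrogen, and the enolate closes to the cis-fused oxirane; C1' and C2' are set together by the tartrate (reagent control), the C4'=C5' enone is spared because its β-carbon is fully substituted, and any minor epoxide is a separable diastereomer.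

Step 13
Reactants: 18 (1S,6R)-1-(drimenylmethyl)-4-(hydroxymethyl)-5,5-dimethoxy-7-oxabicyclo[4.1.0]hept-3-en-2-one
Product: 19 (1S,6R)-1-(drimenylmethyl)-4-(hydroxymethyl)-7-oxabicyclo[4.1.0]hept-3-ene-2,5-dione
Conditions: 48% aq. HF, MeCN, 0 °C to rt
Reagents that add atoms: water, O
Why: Acid hydrolysis of the dimethyl ketal with aqueous HF in MeCN, the mild acid used to unmask epoxy quinone monoketals, which should ionise the ketal next to the oxirane without opening the oxirane or protonating the C8=C17 alkene; no stereocentre is touched.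

Step 14
Reactants: 19 (1S,6R)-1-(drimenylmethyl)-4-(hydroxymethyl)-7-oxabicyclo[4.1.0]hept-3-ene-2,5-dione
Product: 20 (1S,5R,6S)-1-(drimenylmethyl)-5-hydroxy-4-(hydroxymethyl)-7-oxabicyclo[4.1.0]hept-3-en-2-one (target)
Conditions: i-Bu2AlH (excess), THF, −78 °C; aq. potassium sodium tartrate
Reagents that add atoms: none
Why: Hydroxyl-directed aluminium hydride reduction of an epoxyquinone, in which the aluminium alkoxide of the C4' hydroxymethyl chelates and activates the neighbouring C3' carbonyl (C6' is also shielded by the quaternary C1') and hydride is delivered from i-Bu2AlH bound to the oxirane oxygen, i.e. syn to the oxirane, so the new C3' hydroxyl should end anti to it (3'R).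

**Compound list**
1 | (+)-sclareolide | C[C@]12CCCC([C@@H]1CC[C@@]3([C@@H]2CC(=O)O3)C)(C)C | starting material
2 | 3β-hydroxysclareolide | C[C@@]12CC[C@H]3C(C)(C)[C@@H](O)CC[C@]3(C)[C@H]1CC(=O)O2 | intermediate
3 | 3β-(tert-butyldimethylsilyloxy)sclareolide | C[C@@]12CC[C@H]3C(C)(C)[C@@H](O[Si](C)(C)C(C)(C)C)CC[C@]3(C)[C@H]1CC(=O)O2 | intermediate
4 | ring-opened Weinreb amide, 8α-OH, 8β-CH3, 3β-OTBS | C[C@@]1(O)CC[C@H]2C(C)(C)[C@@H](O[Si](C)(C)C(C)(C)C)CC[C@]2(C)[C@H]1CC(=O)N(C)OC | intermediate
5 | 8(17)-ene Weinreb amide, 3β-OTBS | C=C1CC[C@H]2C(C)(C)[C@@H](O[Si](C)(C)C(C)(C)C)CC[C@]2(C)[C@H]1CC(=O)N(C)OC | intermediate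
6 | 8(17)-en-12-al, 3β-OTBS | C=C1CC[C@H]2C(C)(C)[C@@H](O[Si](C)(C)C(C)(C)C)CC[C@]2(C)[C@H]1CC=O | intermediate
7 | terminal alkyne C9–C11H2–C12≡CH, 3β-OTBS, 8(17)-ene | C=C1CC[C@H]2C(C)(C)[C@@H](O[Si](C)(C)C(C)(C)C)CC[C@]2(C)[C@H]1CC#C | intermediate
8 | 2-bromoallyl alcohol | C=C(Br)CO | starting material
9 | (2-bromoallyloxy)triisopropylsilane | C=C(Br)CO[Si](C(C)C)(C(C)C)C(C)C | intermediate
10 | chromium hexacarbonyl | O=C=[Cr](=C=O)(=C=O)(=C=O)(=C=O)=C=O | starting material
11 | 2-lithio-3-(triisopropylsilyloxy)propene | [Li]C(=C)CO[Si](C(C)C)(C(C)C)C(C)C | intermediate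
12 | lithium [2-(triisopropylsilyloxymethyl)acryloyl]pentacarbonylchromate | [Li+].[O-]C(C(=C)CO[Si](C(C)C)(C(C)C)C(C)C)=[Cr](=C=O)(=C=O)(=C=O)(=C=O)=C=O | intermediate
13 | pentacarbonyl{methoxy[3-(triisopropylsilyloxy)prop-1-en-2-yl]carbene}chromium | COC(C(=C)CO[Si](C(C)C)(C(C)C)C(C)C)=[Cr](=C=O)(=C=O)(=C=O)(=C=O)=C=O | intermediate
14 | tricarbonyl(η6-arene)chromium complex of phenol 15 | C=C1CC[C@H]2C(C)(C)[C@@H](O[Si](C)(C)C(C)(C)C)CC[C@]2(C)[C@H]1Cc1cc(OC)c(CO[Si](C(C)C)(C(C)C)C(C)C)cc1O.[Cr](=C=O)(=C=O)=C=O | intermediate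
15 | 2-(O-TBS drimenylmethyl)-4-methoxy-5-[(triisopropylsilyloxy)methyl]phenol | C=C1CC[C@H]2C(C)(C)[C@@H](O[Si](C)(C)C(C)(C)C)CC[C@]2(C)[C@H]1Cc1cc(OC)c(CO[Si](C(C)C)(C(C)C)C(C)C)cc1O | intermediate
16 | 2-(drimenylmethyl)-5-(hydroxymethyl)-4-methoxyphenol | C=C1CC[C@H]2C(C)(C)[C@@H](O)CC[C@]2(C)[C@H]1Cc1cc(OC)c(CO)cc1O | intermediate
17 | quinone monoketal (C6' ketone, C3' dimethyl ketal) | C=C1CC[C@H]2C(C)(C)[C@@H](O)CC[C@]2(C)[C@H]1CC1=CC(OC)(OC)C(CO)=CC1=O | intermediate
18 | (1'S,2'R)-epoxy ketal | C=C1CC[C@H]2C(C)(C)[C@@H](O)CC[C@]2(C)[C@H]1C[C@]12O[C@H]1C(OC)(OC)C(CO)=CC2=O | intermediate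
19 | (1'S,2'R)-epoxyquinone | C=C1CC[C@H]2C(C)(C)[C@@H](O)CC[C@]2(C)[C@H]1C[C@]12O[C@H]1C(=O)C(CO)=CC2=O | intermediate
20 | CNP0156414.3, (1'S,2'S,3'R); the C2' descriptor changes from 19 only through CIP ranking | C=C1CC[C@H]2C(C)(C)[C@@H](O)CC[C@]2(C)[C@H]1C[C@]12O[C@H]1[C@H](O)C(CO)=CC2=O | target

**Count**
Total: 14 steps. Longest linear sequence: 12 steps (steps 1–6 and 9–14); the carbene branch is steps 7–8.

**Steps most likely to fail**

1. Step 12: poor or reversed facial selectivity of peroxide delivery, since the α-alkyl group on C1' and a dimethyl ketal are not the best-studied combination for the tartrate aggregate. The fallback replaces reagent control by an auxiliary in the ketal. It sets out from 17: exchange of the dimethyl ketal with (2S,4S)-pentane-2,4-diol (PPTS, benzene, rt) gives the spiro dioxane dienone F1, whose ring methyls differentiate the two faces of C1'=C2'. Epoxidation with Ph3COOH and KN(SiMe3)2 in THF at −35 °C should then give the epoxy dioxane F2 (the enantiomeric diol is taken if induction runs the wrong way, and the minor epoxide is a separable diastereomer). Aqueous HF in MeCN hydrolyses the dioxane and the route is rejoined at 19.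

2. Step 14: hydride attack on the face anti to the oxirane (giving the 3'-epimer) or competing reduction at C6'. The fallback accepts the syn alcohol and inverts it. It sets out from 19: NaBH4 with CeCl3·7H2O in MeOH at −78 °C, which should add hydride anti to the oxirane, gives the 3'-epimer F3. TBSCl and imidazole silylate only the primary hydroxyl, giving the primary silyl ether F4. A Mitsunobu reaction (4-nitrobenzoic acid, PPh3, DIAD, THF, 0 °C) inverts C3' to the 4-nitrobenzoate F5; the neopentylic decalin C3 hydroxyl should not react. K2CO3 in MeOH at 0 °C cleaves the ester to the silyl ether of the target F6, and HF·pyridine in THF removes the silyl group, coming back to the route at 20.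

3. Step 8: loss of the vinyllithium by O-to-C silyl migration or β-elimination of silanolate before it is captured by Cr(CO)6. The fallback avoids the vinyllithium and acylates a chromate dianion instead. It sets out from 10 and commercial methyl 2-(hydroxymethyl)acrylate F7: silylation (TIPSCl, imidazole) gives the ester F8, LiOH in THF/H2O the acid F9, and (COCl)2 with cat. DMF the acid chloride F10. Reduction of 10 with KC8 in THF gives K2Cr(CO)5 F11, which is acylated by F10 at −78 °C to the potassium acylchromate F12. O-methylation with Me3OBF4 as in step 8 returns to the route at 13.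

**Further compounds**
F1 | step 12 | (2S,4S)-pentane-2,4-diol ketal of dienone 17 | C=C1CC[C@H]2C(C)(C)[C@@H](O)CC[C@]2(C)[C@H]1CC1=CC3(O[C@@H](C)C[C@H](C)O3)C(CO)=CC1=O
F2 | step 12 | (1'S,2'R)-oxirane of F1 | C=C1CC[C@H]2C(C)(C)[C@@H](O)CC[C@]2(C)[C@H]1C[C@]12O[C@H]1C3(O[C@@H](C)C[C@H](C)O3)C(CO)=CC2=O
F3 | step 14 | 3'-epimer of 20 (hydroxyl syn to the oxirane) | C=C1CC[C@H]2C(C)(C)[C@@H](O)CC[C@]2(C)[C@H]1C[C@]12O[C@H]1[C@@H](O)C(CO)=CC2=O
F4 | step 14 | primary TBS ether of F3 | C=C1CC[C@H]2C(C)(C)[C@@H](O)CC[C@]2(C)[C@H]1C[C@]12O[C@H]1[C@@H](O)C(CO[Si](C)(C)C(C)(C)C)=CC2=O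
F5 | step 14 | 4-nitrobenzoate with inverted C3', primary TBS ether | C=C1CC[C@H]2C(C)(C)[C@@H](O)CC[C@]2(C)[C@H]1C[C@]12O[C@H]1[C@H](OC(=O)c3ccc(cc3)[N+](=O)[O-])C(CO[Si](C)(C)C(C)(C)C)=CC2=O
F6 | step 14 | primary TBS ether of 20 | C=C1CC[C@H]2C(C)(C)[C@@H](O)CC[C@]2(C)[C@H]1C[C@]12O[C@H]1[C@H](O)C(CO[Si](C)(C)C(C)(C)C)=CC2=O
F7 | step 8 | methyl 2-(hydroxymethyl)acrylate | C=C(CO)C(=O)OC
F8 | step 8 | methyl 2-[(triisopropylsilyloxy)methyl]acrylate | C=C(CO[Si](C(C)C)(C(C)C)C(C)C)C(=O)OC
F9 | step 8 | 2-[(triisopropylsilyloxy)methyl]acrylic acid | C=C(CO[Si](C(C)C)(C(C)C)C(C)C)C(=O)O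
F10 | step 8 | 2-[(triisopropylsilyloxy)methyl]acryloyl chloride | C=C(CO[Si](C(C)C)(C(C)C)C(C)C)C(Cl)=O
F11 | step 8 | dipotassium pentacarbonylchromate K2Cr(CO)5 | [K+].[K+].O=C=[Cr-2](=C=O)(=C=O)(=C=O)=C=O
F12 | step 8 | potassium [2-(triisopropylsilyloxymethyl)acryloyl]pentacarbonylchromate | [K+].[O-]C(C(=C)CO[Si](C(C)C)(C(C)C)C(C)C)=[Cr](=C=O)(=C=O)(=C=O)(=C=O)=C=O
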